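## Retrosynthetic overview

1. Tangeretin ⇒ ring C opened at O1–C2: a 2′-hydroxyaryl ynone that closes by 6-endo oxa-Michael addition.
2. Ynone C(=O)–C(sp) bond ⇒ 2-hydroxy-3,4,5,6-tetramethoxybenzaldehyde, used as an acyl anion (carbene-derived Breslow intermediate), plus an alkynyl cation equivalent (alkynyl(phenyl)iodonium tosylate).
3. Aldehyde ⇒ ortho-formylation of 2,3,4,5-tetramethoxyphenol ⇒ ortho-lithiation/borylation/oxidation of 1,2,3,4-tetramethoxybenzene.
4. Iodonium salt ⇒ 4-ethynylanisole + Koser's reagent.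
5. Ring order: rings A and B are bought intact; ring C is formed last, in the same flask as the key C–C bond.

Assumption: tangeretin has no stereocentres, so the given SMILES defines one achiral compound and no stereocontrol is needed; 1,2,3,4-tetramethoxybenzene, 4-ethynylanisole and Koser's reagent are taken as catalogue chemicals.

## Route

Step 1
Reactants: 1 1,2,3,4-tetramethoxybenzene
Product: 4 2,3,4,5-tetramethoxyphenol, via aryllithium 2 (not isolated), via lithium aryltrimethoxyborate 3 (not isolated)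
Conditions: n-BuLi, TMEDA, THF, 0 °C to rt; B(OMe)3, −78 °C to rt; AcOH, 30% aq. H2O2, 0 °C to rt
Reagents that add atoms: hydrogen peroxide, OO (n-BuLi and trimethyl borate, COB(OC)OC, leave atoms only in the transient 2 and 3)
Why: Directed ortho-metalation at the only type of ring hydrogen, borylation of the aryllithium and peroxide oxidation of the C–B bond (1,2-aryl shift to oxygen) give the phenol; no stereocentre is formed.

Step 2
Reactants: 4 2,3,4,5-tetramethoxyphenol
Product: 6 2-hydroxy-3,4,5,6-tetramethoxybenzaldehyde, via salicyl alcohol 5 (not isolated)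
Conditions: MgCl2, Et3N, (CH2O)n, MeCN, reflux; 1 M HCl work-up
Reagents that add atoms: formaldehyde (as paraformaldehyde), C=O
Why: Magnesium-phenoxide-directed ortho-formylation (Casnati–Skattebøl): the chelated phenoxide adds formaldehyde at the single free ortho position and a second formaldehyde oxidises the salicyl alcohol by hydride transfer; no stereocentre is formed.

Step 3
Reactants: 7 4-ethynylanisole
Product: 8 [(4-methoxyphenyl)ethynyl](phenyl)iodonium 4-methylbenzenesulfonate
Conditions: PhI(OH)OTs, 4 Å MS, CH2Cl2, 0 °C to rt, dark; precipitate with Et2O, keep at −20 °C and use at once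
Reagents that add atoms: [hydroxy(tosyloxy)iodo]benzene (Koser's reagent), Cc1ccc(cc1)S(=O)(=O)OI(O)c1ccccc1
Why: Known reaction of terminal arylalkynes with Koser's reagent: ligand exchange at trivalent iodine with loss of water gives the alkynyl(phenyl)iodonium tosylate, an alkynyl cation equivalent; no stereocentre is formed.

Step 4
Reactants: 6 2-hydroxy-3,4,5,6-tetramethoxybenzaldehyde; 8 [(4-methoxyphenyl)ethynyl](phenyl)iodonium 4-methylbenzenesulfonate
Product: 12 tangeretin, via Breslow intermediate 9 (not isolated), via hydroxy ynone 10 (not isolated), via enaminone 11 (not isolated)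
Conditions: 4,5-dimethyl-3-(2,4,6-trimethylphenyl)thiazol-3-ium perchlorate (20 mol %), TMEDA (1.5 equiv), 4 Å MS, toluene, −40 °C to rt; then Et2NH, EtOH, 50 °C
Reagents that add atoms: none
Why: Proposed new method: the thiazol-2-ylidene adds to the aldehyde of 6 to give Breslow intermediate 9, whose acyl-anion carbon attacks the electrophilic alkynyl carbon on trivalent iodine in 8 (loss of PhI, then release of the carbene) to give ynone 10, after which Et2NH adds to the ynone (enaminone 11) and the ortho-OH closes ring C 6-endo by addition–elimination, which avoids the 5-exo aurone; the closest known reaction types are the carbene-catalysed C–H alkynylation of aldehydes with alkynyl(aryl)iodonium salts to ynones and the secondary-amine-mediated cyclisation of 2′-hydroxyaryl ynones to flavones; new here are the free, hydrogen-bonded ortho-phenol (expected to be a far weaker nucleophile than the Breslow carbon under TMEDA in toluene), the doubly ortho-substituted aldehyde (hence a thiazolylidene with one open flank) and the one-pot cascade; no stereocentre is formed.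

## Compound list

1 | 1,2,3,4-tetramethoxybenzene | COc1ccc(OC)c(OC)c1OC | starting material
2 | (2,3,4,5-tetramethoxyphenyl)lithium | [Li]c1cc(OC)c(OC)c(OC)c1OC | intermediate
3 | lithium trimethoxy(2,3,4,5-tetramethoxyphenyl)borate | [Li+].CO[B-](OC)(OC)c1cc(OC)c(OC)c(OC)c1OC | intermediate
4 | 2,3,4,5-tetramethoxyphenol | Oc1cc(OC)c(OC)c(OC)c1OC | intermediate
5 | 2-(hydroxymethyl)-3,4,5,6-tetramethoxyphenol (present as its magnesium phenoxide) | OCc1c(O)c(OC)c(OC)c(OC)c1OC | intermediate
6 | 2-hydroxy-3,4,5,6-tetramethoxybenzaldehyde | O=Cc1c(O)c(OC)c(OC)c(OC)c1OC | intermediate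
7 | 4-ethynylanisole (1-ethynyl-4-methoxybenzene) | COc1ccc(C#C)cc1 | starting material
8 | [(4-methoxyphenyl)ethynyl](phenyl)iodonium 4-methylbenzenesulfonate | COc1ccc(cc1)C#C[I+]c1ccccc1.Cc1ccc(cc1)S(=O)(=O)[O-] | intermediate
9 | Breslow intermediate: 2-{hydroxy[4,5-dimethyl-3-(2,4,6-trimethylphenyl)thiazol-2(3H)-ylidene]methyl}-3,4,5,6-tetramethoxyphenol (enol geometry not defined) | OC(=C1SC(C)=C(C)N1c1c(C)cc(C)cc1C)c1c(O)c(OC)c(OC)c(OC)c1OC | intermediate
10 | 1-(2-hydroxy-3,4,5,6-tetramethoxyphenyl)-3-(4-methoxyphenyl)prop-2-yn-1-one | COc1ccc(cc1)C#CC(=O)c1c(O)c(OC)c(OC)c(OC)c1OC | intermediate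
11 | (E)-3-(diethylamino)-1-(2-hydroxy-3,4,5,6-tetramethoxyphenyl)-3-(4-methoxyphenyl)prop-2-en-1-one | CCN(CC)/C(c1ccc(OC)cc1)=C/C(=O)c1c(O)c(OC)c(OC)c(OC)c1OC | intermediate
12 | tangeretin, 5,6,7,8-tetramethoxy-2-(4-methoxyphenyl)-4H-chromen-4-one (achiral) | COc1ccc(-c2cc(=O)c3c(OC)c(OC)c(OC)c(OC)c3o2)cc1 | target

## Step count and risks

Total step count: 4. Longest linear sequence: 3 (steps 1, 2, 4); step 3 is a one-step side branch.

Steps most likely to fail:

**Step 4.** The aldehyde is electron-rich and flanked on both sides, so Breslow formation may be slow. The phenol or the free carbene may also consume 8. The fallback uses a stoichiometric masked acyl anion (Corey–Seebach); it sets out from 6 and comes back at 12. Aldehyde 6 with 1,3-propanedithiol and BF3·OEt2 in CH2Cl2 gives 2-(1,3-dithian-2-yl)-3,4,5,6-tetramethoxyphenol F1. Double deprotonation (n-BuLi 2.2 equiv, TMEDA, THF, −30 °C) and opening of 2-(4-methoxyphenyl)oxirane at its CH2 end gives racemic 2-{2-[2-hydroxy-2-(4-methoxyphenyl)ethyl]-1,3-dithian-2-yl}-3,4,5,6-tetramethoxyphenol F2. MeI/CaCO3 in aqueous MeCN unmasks the ketone to racemic 3-hydroxy-1-(2-hydroxy-3,4,5,6-tetramethoxyphenyl)-3-(4-methoxyphenyl)propan-1-one F3. Catalytic TsOH in warm toluene dehydrates it to (E)-1-(2-hydroxy-3,4,5,6-tetramethoxyphenyl)-3-(4-methoxyphenyl)prop-2-en-1-one F4. Catalytic I2 in DMSO at 130 °C then gives 12 by oxidative cyclisation, which also erases the earlier stereocentre.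

**Step 3.** The electron-rich arylalkynyl iodonium salt 8 may decompose on formation or storage. The fallback avoids it by attaching ring B last; it sets out from 6 and comes back at 12. The carbene-catalysed coupling of step 4 is run with the bench-stable phenyl[(trimethylsilyl)ethynyl]iodonium trifluoromethanesulfonate to give 1-(2-hydroxy-3,4,5,6-tetramethoxyphenyl)-3-(trimethylsilyl)prop-2-yn-1-one F5. K2CO3 in MeOH removes silicon and closes ring C to 5,6,7,8-tetramethoxy-4H-chromen-4-one F6. Conjugate addition of 4-methoxyphenylboronic acid, catalysed by Pd(OCOCF3)2 (divalent palladium) with 2,2′-bipyridine in aqueous AcOH, gives racemic 5,6,7,8-tetramethoxy-2-(4-methoxyphenyl)chroman-4-one F7. I2 in DMSO at 130 °C dehydrogenates it to 12.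

**Step 2.** The very electron-rich phenol 4 may give methylene-bridged dimers or oxidise instead of formylating cleanly. The fallback installs the formyl group by directed lithiation; it sets out from 4 and comes back at 6. MOMCl/NaH in THF gives 1-(methoxymethoxy)-2,3,4,5-tetramethoxybenzene F8. n-BuLi/TMEDA in THF at 0 °C lithiates the only free position (ortho to OMOM), and DMF then gives 2-(methoxymethoxy)-3,4,5,6-tetramethoxybenzaldehyde F9. HCl in MeOH removes the acetal to give 6.

## Further compounds

F1 | step 4 | 2-(1,3-dithian-2-yl)-3,4,5,6-tetramethoxyphenol | Oc1c(C2SCCCS2)c(OC)c(OC)c(OC)c1OC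
F2 | step 4 | 2-{2-[2-hydroxy-2-(4-methoxyphenyl)ethyl]-1,3-dithian-2-yl}-3,4,5,6-tetramethoxyphenol (racemic) | COc1ccc(cc1)C(O)CC1(SCCCS1)c1c(O)c(OC)c(OC)c(OC)c1OC
F3 | step 4 | 3-hydroxy-1-(2-hydroxy-3,4,5,6-tetramethoxyphenyl)-3-(4-methoxyphenyl)propan-1-one (racemic) | COc1ccc(cc1)C(O)CC(=O)c1c(O)c(OC)c(OC)c(OC)c1OC
F4 | step 4 | (E)-1-(2-hydroxy-3,4,5,6-tetramethoxyphenyl)-3-(4-methoxyphenyl)prop-2-en-1-one | COc1ccc(/C=C/C(=O)c2c(O)c(OC)c(OC)c(OC)c2OC)cc1
F5 | step 3 | 1-(2-hydroxy-3,4,5,6-tetramethoxyphenyl)-3-(trimethylsilyl)prop-2-yn-1-one | C[Si](C)(C)C#CC(=O)c1c(O)c(OC)c(OC)c(OC)c1OC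
F6 | step 3 | 5,6,7,8-tetramethoxy-4H-chromen-4-one | COc1c(OC)c(OC)c2c(c1OC)c(=O)cco2
F7 | step 3 | 5,6,7,8-tetramethoxy-2-(4-methoxyphenyl)chroman-4-one (racemic) | COc1ccc(cc1)C1CC(=O)c2c(OC)c(OC)c(OC)c(OC)c2O1
F8 | step 2 | 1-(methoxymethoxy)-2,3,4,5-tetramethoxybenzene | COCOc1cc(OC)c(OC)c(OC)c1OC
F9 | step 2 | 2-(methoxymethoxy)-3,4,5,6-tetramethoxybenzaldehyde | COCOc1c(C=O)c(OC)c(OC)c(OC)c1OC
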